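**Strategy.** C4 of the tetralin ring is bonded to two arene carbons that each stand ortho to an oxygen (C2′ of the naphthol, C4a of the anisole ring), and O1 sits 1,4 to it. C1–C4 plus O1 are therefore a hidden 2,3-dihydrofuran whose C5 is a latent aldehyde. An asymmetric Heck arylation of 2,3-dihydrofuran sets C1. In the key step, acid joins this enol ether to 8-methoxy-1-naphthol. The resulting 2,5-diaryltetrahydrofuran opens to an o-quinone methide, and C4a closes the carbocycle C1–C2–C3–C4–C4a–C8a. This frees O1–H and sets C4. A chlorine para to the methoxy group steers the closure and is removed last.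

Key step: step 3

Assumption: C1–C8a number the tetralin unit of the target (C1 carbinol, C4 diarylmethine, C5 methoxy-bearing carbon) and primed numbers the naphthol unit. Compounds 1, 3 and 5 are taken as catalogue chemicals.

**Step 1**
Reactants: 1 2-chloro-5-methoxyphenol
Product: 2 2-chloro-5-methoxyphenyl trifluoromethanesulfonate
Conditions: Tf2O (1.1 equiv), pyridine (2 equiv), CH2Cl2, 0 °C
Reagents that add atoms: trifluoromethanesulfonic anhydride, O=S(=O)(OS(=O)(=O)C(F)(F)F)C(F)(F)F
Why: Plain O-sulfonylation of a phenol, which turns C–O into the Heck handle while the C–Cl bond stays as the later blocking group; no stereocentre is involved.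

**Step 2**
Reactants: 2 2-chloro-5-methoxyphenyl trifluoromethanesulfonate; 3 2,3-dihydrofuran (5 equiv)
Product: 4 (2S)-2-(2-chloro-5-methoxyphenyl)-2,3-dihydrofuran
Conditions: Pd(OAc)2 (3 mol%), (S)-BINAP (6 mol%), 1,8-bis(dimethylamino)naphthalene (proton sponge, 3 equiv), toluene, 40 °C; chromatography on base-washed silica
Reagents that add atoms: none
Why: In this cationic asymmetric Mizoroki–Heck arylation, Ar–Pd(BINAP)+ adds syn across the enol ether with the aryl group next to oxygen, and β-hydride elimination/re-insertion moves the double bond to the new enol ether position; (S)-BINAP selects the alkene face and sets the S centre (later C1), the minor 2,5-dihydrofuran isomer (enriched in the opposite configuration) is removed by chromatography, and C–Cl is inert to Pd/BINAP at this temperature.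

**Step 3**
Reactants: 4 (2S)-2-(2-chloro-5-methoxyphenyl)-2,3-dihydrofuran; 5 8-methoxynaphthalen-1-ol
Product: 9 (1S,4R)-8-chloro-4-(1-hydroxy-8-methoxynaphthalen-2-yl)-5-methoxy-1,2,3,4-tetrahydronaphthalen-1-ol, via naphthyl acetal 6 (not isolated), via C-aryl tetrahydrofuran 7 (not isolated), via o-quinone methide 8 (not isolated)
Conditions: 5 (1.0 equiv), Tf2NH (5 mol%), CH2Cl2, Ar, −78 °C, slow addition of 4 (1.0 equiv), then to −20 °C; then transfer into HFIP/CH2Cl2 (to ca. 2 mM), 0 °C to rt
Reagents that add atoms: none
Why: Protonation of 4 at its β-carbon gives a cyclic oxocarbenium ion that 5 captures first on oxygen (6) and then, by the Fries-type O→C shift known from aryl C-glycoside synthesis, at the ortho carbon C2′ (7); in the ionising medium the C–O bond of 7 at the naphthol-bearing carbon breaks to the o-quinone methide 8 (reacting as its O-protonated cation), which frees O1–H, and C4a attacks C4 with rearomatisation. The closest known reaction types are the acid-induced rearrangement of 2,5-diaryltetrahydrofuran lignans into aryltetralins and the Friedel–Crafts alkylation of arenes by o-quinone methides. The one ring closed is the carbocycle C1–C2–C3–C4–C4a–C8a, by a 6-exo-trig Friedel–Crafts attack on the exocyclic C4=C2′ bond, and because re-closure of 8 to 7 through O1 is reversible, the irreversible C–C closure should drain the equilibrium. C1 is not touched and keeps the S configuration of 4, while C4 is set relative to it: the chlorine at C8 holds H1 in the arene plane and O1 pseudoaxial, the methoxy group at C5 forces the naphthyl group pseudoaxial as the bond forms, and pseudoaxial groups at C1 and C4 of a half-chair lie on opposite faces (trans, 4R). On the anisole ring the chlorine occupies the normally preferred position para to methoxy (the halogen-blocking tactic of isoquinoline synthesis), so only the ortho carbon C4a can give a six-membered ring, and the same ring (methoxy meta, chlorine ortho to C1) keeps the C1–O bond from ionising. Ortho selectivity on the naphthol rests on the O→C pathway, and capture of 8 by enol ether, free naphthol or another naphthol nucleus is held back by the 1:1 stoichiometry, by full consumption of 4 and 5 in the cold stage and by high dilution in the second stage.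

**Step 4**
Reactants: 9 (1S,4R)-8-chloro-4-(1-hydroxy-8-methoxynaphthalen-2-yl)-5-methoxy-1,2,3,4-tetrahydronaphthalen-1-ol
Product: 10 (1S,4R)-4-(1-hydroxy-8-methoxynaphthalen-2-yl)-5-methoxy-1,2,3,4-tetrahydronaphthalen-1-ol
Conditions: H2 (1 atm), 10% Pd/C, Et3N (1.5 equiv), degassed MeOH, rt
Reagents that add atoms: none
Why: This is a heterogeneous palladium-catalysed hydrodechlorination in which the amine takes up HCl, speeds C–Cl cleavage and suppresses hydrogenolysis of the benzylic C1–O bond; neither stereocentre is touched.

**Compound list**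
1 | 2-chloro-5-methoxyphenol | COc1ccc(Cl)c(O)c1 | starting material
2 | 2-chloro-5-methoxyphenyl trifluoromethanesulfonate | COc1ccc(Cl)c(OS(=O)(=O)C(F)(F)F)c1 | intermediate
3 | 2,3-dihydrofuran | C1=COCC1 | starting material
4 | (2S)-2-(2-chloro-5-methoxyphenyl)-2,3-dihydrofuran | COc1ccc(Cl)c([C@@H]2CC=CO2)c1 | intermediate
5 | 8-methoxynaphthalen-1-ol | COc1cccc2cccc(O)c12 | starting material
6 | (2S)-2-(2-chloro-5-methoxyphenyl)-5-[(8-methoxynaphthalen-1-yl)oxy]oxolane, acetal epimers | COc1ccc(Cl)c([C@@H]2CCC(Oc3cccc4cccc(OC)c34)O2)c1 | intermediate (not isolated)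
7 | 2-[(5S)-5-(2-chloro-5-methoxyphenyl)oxolan-2-yl]-8-methoxynaphthalen-1-ol, C2 epimers | COc1ccc(Cl)c([C@@H]2CCC(c3ccc4cccc(OC)c4c3O)O2)c1 | intermediate (not isolated)
8 | 2-[(4S)-4-(2-chloro-5-methoxyphenyl)-4-hydroxybutylidene]-8-methoxynaphthalen-1(2H)-one | COc1ccc(Cl)c([C@@H](O)CCC=C2C=Cc3cccc(OC)c3C2=O)c1 | intermediate (not isolated)
9 | (1S,4R)-8-chloro-4-(1-hydroxy-8-methoxynaphthalen-2-yl)-5-methoxy-1,2,3,4-tetrahydronaphthalen-1-ol | COc1ccc(Cl)c2c1[C@@H](c1ccc3cccc(OC)c3c1O)CC[C@@H]2O | intermediate
10 | (1S,4R)-4-(1-hydroxy-8-methoxynaphthalen-2-yl)-5-methoxy-1,2,3,4-tetrahydronaphthalen-1-ol | COc1cccc2c1[C@@H](c1ccc3cccc(OC)c3c1O)CC[C@@H]2O | target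

**Total step count:** 4. **Longest linear sequence:** 4 (1 → 2 → 4 → 9 → 10).

**Steps most likely to fail**

*Step 3.*
- **Risk:** Alkylation at the para carbon C4′ of the naphthol may outrun the slow closure onto the hindered, chlorine-deactivated C4a. This can happen in the union and later as intermolecular capture of the o-quinone methide, and it would lead to regioisomers and oligomers.
- **Fallback:** Block C4′ as well. The fallback sets out from 5. Para-chlorination (SO2Cl2, CH2Cl2, 0 °C) should give 4-chloro-8-methoxynaphthalen-1-ol F1. The acid cascade with 4 then has only C2′ open and should give (1S,4R)-8-chloro-4-(4-chloro-1-hydroxy-8-methoxynaphthalen-2-yl)-5-methoxy-1,2,3,4-tetrahydronaphthalen-1-ol F2. Hydrogenolysis over Pd/C with extra Et3N should remove both chlorines at once, and the fallback comes back to the route at 10.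

*Step 2.*
- **Risk:** Insertion of the ortho-substituted arylpalladium cation may be slow, double-bond migration may be incomplete (a mixture of dihydrofuran isomers), and the enantiomeric purity may erode.
- **Fallback:** Set C1 by ketone reduction instead. The fallback sets out from 2.
  - Carbonylative Negishi coupling with (3-ethoxy-3-oxopropyl)zinc bromide under CO (PdCl2(dppf), LiCl, THF) should give ethyl 4-(2-chloro-5-methoxyphenyl)-4-oxobutanoate F3.
  - Noyori transfer hydrogenation (RuCl[(S,S)-TsDPEN](p-cymene), HCO2H/Et3N) with acid-induced lactonisation should give (5S)-5-(2-chloro-5-methoxyphenyl)dihydrofuran-2(3H)-one F4.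
  - DIBAL-H at −78 °C should give (5S)-5-(2-chloro-5-methoxyphenyl)oxolan-2-ol F5.
  - Under the acid of step 3 (with molecular sieves) F5 ionises to the same oxocarbenium ion as 4, and the fallback comes back to the route at 9.

*Step 4.*
- **Risk:** The benzylic C1–O bond may be hydrogenolysed, C–Cl cleavage on the electron-rich hindered ring may stall, or an internal redox through a C1 alkoxide on palladium may erase C1.
- **Fallback:** Mask the hydroxyl groups and use a homogeneous hydride source. The fallback sets out from 9.
  - TBSOTf/2,6-lutidine should give the O1,O1′-bis(tert-butyldimethylsilyl) ether of 9 F6.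
  - Pd(OAc)2/XPhos with HCO2Na in DMF at 80 °C should give the O1,O1′-bis(tert-butyldimethylsilyl) ether of 10 F7.
  - TBAF in THF then frees both hydroxyl groups, and the fallback comes back to the route at 10.

**Further compounds**
F1 | step 3 | 4-chloro-8-methoxynaphthalen-1-ol | COc1cccc2c(Cl)ccc(O)c12
F2 | step 3 | (1S,4R)-8-chloro-4-(4-chloro-1-hydroxy-8-methoxynaphthalen-2-yl)-5-methoxy-1,2,3,4-tetrahydronaphthalen-1-ol | COc1ccc(Cl)c2c1[C@@H](c1cc(Cl)c3cccc(OC)c3c1O)CC[C@@H]2O
F3 | step 2 | ethyl 4-(2-chloro-5-methoxyphenyl)-4-oxobutanoate | CCOC(=O)CCC(=O)c1cc(OC)ccc1Cl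
F4 | step 2 | (5S)-5-(2-chloro-5-methoxyphenyl)dihydrofuran-2(3H)-one | COc1ccc(Cl)c([C@@H]2CCC(=O)O2)c1
F5 | step 2 | (5S)-5-(2-chloro-5-methoxyphenyl)oxolan-2-ol | COc1ccc(Cl)c([C@@H]2CCC(O)O2)c1
F6 | step 4 | O1,O1′-bis(tert-butyldimethylsilyl) ether of 9 | COc1ccc(Cl)c2c1[C@@H](c1ccc3cccc(OC)c3c1O[Si](C)(C)C(C)(C)C)CC[C@@H]2O[Si](C)(C)C(C)(C)C
F7 | step 4 | O1,O1′-bis(tert-butyldimethylsilyl) ether of 10 | COc1cccc2c1[C@@H](c1ccc3cccc(OC)c3c1O[Si](C)(C)C(C)(C)C)CC[C@@H]2O[Si](C)(C)C(C)(C)C
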